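The constants were set for the occasion; the rest is arithmetic.

A small charge of protic impurity stands in each flask below, beside first end groups and second end groups that go in at different times, and the question is how many first end groups that react become links rather than rings.

    second end groups → decomposed reagent (k1 = 4.49 × 10⁻⁴ s⁻¹)
    first end groups + second end groups → links (k2 = 0.0308 M⁻¹ s⁻¹)
    first end groups + second end groups → rings, rate k3*[first end groups] as long as [second end groups] is above zero (k3 = 5.47 × 10⁻⁵ s⁻¹)
    second end groups + protic impurity → quenched reagent (k4 = 1.92 M⁻¹ s⁻¹)
    2 second end groups → homo dimer (k5 = 0.0275 M⁻¹ s⁻¹)

all flasks: protic impurity 2.80 mM; time 2.5 h

| charge | first end groups | second end groups | remark |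
|---|---|---|---|
| north-east | 28 mM | 30.8 mM (fed, over 30 min) | all else is in the flask from the start; the feed brings no volume worth counting |
| east | 28 mM | 30.8 mM | everything together at the start |
| south | 28 mM (fed, over 30 min) | 30.8 mM | all else is in the flask from the start; the feed brings no volume worth counting |
| north | 28 mM (fed, over 8.0 min) | 30.8 mM | all else is in the flask from the start; the feed brings no volume worth counting |

- where a step has two of a species, its rate is k times that concentration squared, and two are used at each turn
- run time (north-east): 2.5 h

1. the best flask by share of links in links plus rings; "all alike" if 1.5 percentage points covers them all (north-east / east / south / north / all alike)
2. share of links in links plus rings at the end, north-east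
3. share of links in links plus rings at the end, east
4. share of links in links plus rings at the end, south
5. share of links in links plus rings at the end, north

Follow one first end group. At each moment it faces a fork: it becomes a link at k2 times the level of second end groups, or a ring at k3 whatever that level is, so long as some is there. The two chances are equal at a level of 1.78 mM; this ratio k3/k2 is the break-even level, the effective molarity of ring closing. Links per ring then equal the mean level of second end groups, as first end groups meet it, divided by the break-even level.

Take east and build it up. With the two fork steps, the share at the start is 94.5%. The protic impurity has a half-life of 11.7 s with second end groups held at their charge, against 0.20 h for first end groups by the link step, so it takes 2.80 mM of second end groups early and leaves 28.0 mM, and the share at that moment is still 94.0%. Decomposition and dimer formation then lower the level while rings keep their pace. Let second end groups fall by c times the level plus 2 times k5 times its square, with c = k1 + k2 times the charge of first end groups, 0.00131 s⁻¹. Integrating down to the break-even level takes 26.1 min at a mean level of 8.19 mM, so this reckoning commits to 82.2% for east, a high figure, since rings outrun links below that level. In south the 30 min feed outlasts the 0.43 h half-life of second end groups by step 1 alone, so first end groups arrive at a thinner level, and east should stand ahead of south.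

The forecast names east as best, with 70.5% for north-east, 77% for east, 65% for south and 73% for north, holding that “all at once gives the highest link share”. Its east figure lies below the reckoning's 82.2%.

The simulation gives east as best, with 70.7% for north-east, 77.6% for east, 66.0% for south and 73.1% for north.

East's share moves 5 points at 21.4 mM or 49.6 mM of second end groups, which is what would take it away from the forecast. Read back, east's 77.6% is a mean level of 6.17 mM, less than the reckoned 8.19 mM. The neighbour flask is south with 52 mM of second end groups. Over 30 min, the dimer step by itself thins south's 28.0 mM to 7.42 mM and the neighbour's 49.2 mM to 8.38 mM. Links per ring should therefore rise by a factor of 1.13, which lifts south's 66.0% to 68.7%; the neighbour flask gives 70.3%.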